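Time at constant temperature is the setting that looks open in Sunday's flask, yet the charges set a limit that time does not move. In that closed, stirred flask, substrate and reagent may join reversibly to the intermediate, which may give target and released group. Released group may also tie up substrate as idle adduct or be taken by scavenger, and substrate may decompose.

| setting | Sunday's | Monday's | flask |
|---|---|---|---|
| substrate | 1 M | 1 M | 1.0 M |
| reagent | 0.70 M | 0.35 M | 0.700 M |
| scavenger | 0.80 M | 0.80 M | 0.800 M |
| remark | the very flask that is asked about, followed so far | run made earlier |  |
| time |  |  | 5.0 d |

- Sunday's (time / h: target / %): 6.00: 16.1; 20.0: 46.5; 30.0: 54.4; 48.0: 60.2; 72.0: 66.4; 96.0: 67.3; 120: 70.0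
- Monday's (time / h: target / %): 0.417: 0; 0.667: 0; 0.833: 0; 1.33: 2.7; 2.00: 3.4; 3.00: 3.3; 5.00: 6.7

(standard deviation of a reading: 1 percentage point)

- violet: at 5.0 d add reagent, 50.0% of the amount charged, then wait 5.0 d
- grey: at 5.0 d take out 90% of the released group then present, then wait 5.0 d
- blue: change nothing and wait 5.0 d more
- green: at 5.0 d add substrate, 50.0% of the amount charged, then wait 5.0 d

- target, in percent of the substrate first charged, at 5.0 d
- the option that brings most further target ("none" if no option brings more than 2 percentage points) (violet / grey / blue / green / none)
- target present, in percent of the substrate first charged, after violet
- target present, in percent of the substrate first charged, after green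

- released group is meant together with its idle adduct
- the volume of additions can be left aside
- what may be going on: substrate -> decomposition product; substrate + released group <-> idle adduct; substrate + reagent <-> intermediate; intermediate <-> target + released group; scavenger + released group -> scavenged by-product

Each target in these steps uses one substrate and one reagent. With 0.700 M of reagent against 1.0 M of substrate, Sunday's flask has 70.0%: this is the ceiling, the smaller charge over the substrate first charged. The crossing lies where the two charges are equal. Sunday's charges stand below it, so reagent is the limiting reagent. Sunday's reading at the asked time, 70.0%, lies on the ceiling within the scatter of 1 percentage point, so my own reckoning for now is about the ceiling. Monday's run stops at 6.7%, under its ceiling of 35.0%, and does not test it.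

Blue and grey leave the charges as they are. Green raises substrate, but reagent stays the smaller charge, so in percent of the substrate first charged the ceiling stays at 70.0%. Violet brings the total reagent charged to 1.05 M, past the crossing, so substrate takes over as the smaller charge and the ceiling becomes 100%. That opens 30 points of room, so I choose violet. The ceiling holds no rate, so it does not say how much of that room 5.0 d fills.

The forecast gives 69% now and 70% after green, and it picks violet as best, with 85% after it, on the ground that “Extra reagent should convert most of the remaining substrate”.

The flask gives 68.9% now, 1.1 points under the ceiling, with 1.08% of the charged reagent and 30.3% of the charged substrate still free at 120 h. The best option is violet, with 86.2% after it, which is 14 points under its new ceiling; green gives 70.0%, on its ceiling of 70.0%.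

    substrate → decomposition product (k = 2.30 × 10⁻⁸ s⁻¹)
    substrate + released group ⇌ idle adduct, settled at all times (K = 0.450 M⁻¹)
    substrate + reagent ⇌ intermediate (K = 2.70 M⁻¹, k = 4.80 × 10⁻⁵ M⁻¹ s⁻¹)
    intermediate ⇌ target + released group (K = 1.40 M, k = 5.10 × 10⁻⁵ s⁻¹)
    scavenger + released group → scavenged by-product (k = 2.20 × 10⁻⁴ M⁻¹ s⁻¹)

In the neighbouring flask with 0.42 M of reagent, the ceiling is 42.0%. That flask gives 42.0% at 120 h, with 57.4% of its substrate still free.

The earlier runs and the new flask were generated by integration for an exercise, and the scatter is random.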